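## Structural features

The target is an indane. Five-membered ring B is fused at C3a and C7a to resorcinol ring A (hydroxyls on C4 and C6). Each sp3 carbon of ring B carries one aryl unit: C1 the 4-hydroxybenzoyl group (carbonyl C8 and ring D), C2 the 4-hydroxyphenyl ring C, and C3 the 3,5-dihydroxyphenyl ring E. C1, C2 and C3 are contiguous stereocentres with all three substituents on one face, (1R,2R,3R). The fragile point is C1–H, which is α to the C8 ketone and benzylic: acid or base can epimerise the crowded all-cis triad to the 1,2-trans isomer. The six electron-rich phenols also rule out oxidants while they are free. The real difficulty is therefore the contra-thermodynamic all-cis triad in one absolute sense, together with the unsymmetrical placing of the ring A oxygens (C4–O next to C3a, nothing next to C7a). The key step uses exactly that asymmetry: C7a and C3a are adjacent ring A carbons with the polarity of a 3-alkoxyaryne, and C1 and C3 are the α-carbon and one carbonyl carbon of a 1,3-diketone, so ring A can be inserted into the C1–C3 bond.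

## Logic of the disconnections

23 ⇐ 22. The six O–Si bonds are cut last. Near-neutral fluoride cleavage frees the phenols without touching the epimerisable C1. This demands silyl ethers that are already in place before any stereocentre exists.

22 ⇐ 21. The C8 carbonyl is traced back to a C8 carbinol. The carbinol is the handle through which absolute configuration enters, and it makes C1 configurationally stable during the alkene reduction. The forward oxidation must be non-epimerising.

21 ⇐ 20. The C2–H and C3–H bonds are cut, giving a C2=C3 alkene. Syn delivery of hydrogen to the face opposite the C1 side chain makes two stereocentres from one and gives the all-cis triad. The demand is facial control and no migration of the double bond before reduction.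

20 ⇐ 19. The C8–H bond is cut. In ketone 19 the C1 centre is α to carbonyl, benzylic and allylic, so it racemises freely and a catalyst-controlled reduction can funnel both enantiomers into one. The demand is that reduction of the non-conjugated ketone outruns any drift of the double bond.

19 ⇐ 17 (through 18). Six O–Si bonds are exchanged for six O–CH3 bonds. The exchange is placed where no defined stereocentre exists, so the Lewis acid can do no stereochemical harm. Methyl ethers are what the fluoride-driven key step tolerates.

17 ⇐ 16. The C2=C3 bond is traced to a C3–OH and a C2–H. Ionisation at C3 is easy because ring A donates from its ortho and para oxygens. All diastereomers of 16 converge on one alkene.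

16 ⇐ 12 + 14 (through 15). The C2–C3 and C1–C2 bonds are cut. C2 is an ambiphilic one-carbon unit: as ylide carbon it attacks the C3 ketone, and as epoxide carbon it is attacked by the C1 enolate. This closes ring B and brings in ring C in one operation from an achiral diketone. The demands are that the C8 ketone stays masked as its enolate and that the enolate opens the epoxide at the benzylic C2. 14 ⇐ 13 by cutting the C–S bond.

12 ⇐ 10 + 7 (through 11). The C1–C7a and C3–C3a bonds are cut, which is the key disconnection. It removes ring A from the chain and leaves a symmetrical-looking diketone and an aryne whose own oxygen pattern decides the orientation. The demands are regiochemistry of enolate addition to the aryne and migration of the correct acyl group.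

10 ⇐ 8 + 9. The C1–C3 bond is cut (Claisen). Both partners are commercial, and the ester cannot enolise.

7 ⇐ 5 ⇐ 2 ⇐ 1 (through 3, 4 and 6). The O–S bond, the C–Si bond and the carbamate C–O bond are cut. Silicon is placed by directed metalation between the carbamate oxygen and the C3 methoxy group. This replaces halogenation of the phenol, where the position between the two methoxy groups competes, and so secures the constitution of the aryne precursor.

## Other disconnections considered

Alternative 1: The C1–C2 bond is cut last. A diazo ketone A1, with the C3 stereocentre already set, would be converted by an engineered haem carbene transferase (ferrous haem, buffer) into an iron carbene. The carbene inserts into one benzylic C2–H bond and closes ring B to give A2. A2 carries six acetyl groups and is therefore the hexaacetate, not a pentaacetate.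
- In its favour: ring closure and two stereocentres (C1, C2) arise in one catalyst-controlled step at the final oxidation state of C8. On this point it is better than the chosen plan, which needs a reduction–oxidation detour at C8.
- Against it: A1 needs its own asymmetric synthesis of a 1,1,2-triarylethane stereocentre plus a diazo transfer. The donor–acceptor carbene sits beside a doubly ortho-substituted arene, a very large substrate for a haem pocket, so a directed-evolution campaign would precede any material. The protein must also enforce the less stable cis relation at C1–C2. The aryl acetates may hydrolyse in buffer, and their final removal must again avoid base.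
- Comparison: structurally it defers ring B, whereas the chosen plan defers only hydrogen atoms. Mechanistically it relies on the protein to override substrate preference, whereas the chosen plan gets the all-cis triad from the intrinsic syn addition of hydrogen. In step count it is at best equal once the synthesis of A1 is included.

Alternative 2: The C3–ring E and C2–ring C bonds are cut. A 1-substituted indene A3 with a free C8 alkoxide would take up aryl iodide A4 and arylboronic acid A5 across C2=C3 under Ni(cod)2 and hydroxide. The alkoxide directs both aryl groups to its own face, giving A6.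
- In its favour: it is the most convergent plan, it gives the all-cis triad directly, and it is modular in rings C and E. Its benzyl ethers could be removed by neutral hydrogenolysis after C8 oxidation, so no protecting-group exchange is needed. On these points it is better than the chosen plan.
- Against it: A3 must be a single enantiomer of a 1-substituted indene, a class that isomerises to the 3-substituted indene by base or by sigmatropic hydrogen shift, and hydroxide in alcohol invites exactly that. Directed diarylations of this kind are established for unhindered alkenes, whereas here C3 is flanked by the C4 benzyloxy group. The regiochemistry needs the five-membered oxanickelacycle to win over benzylic nickel at C3, and β-hydride elimination would give Heck products.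
- Comparison: it ends with the same C8 carbinol and so shares the final oxidation with the chosen plan (equal there). It replaces a stepwise polar construction by one three-component coupling that carries three selectivity demands at once. It would be shorter if the coupling held.

Alternative 3: Ring A is cut at C3a–C4 and C7–C7a. The dianion of aroylcyclopentanone A7 would be acylated at C3a by ketal ester A8. Unmasking of the C6 ketone then lets the C7 methyl carbon close onto C7a with aromatisation to give A9.
- In its favour: ring A is built with its 4,6-oxygens free and in the right place by construction, as securely as the aryne polarity does it (equal on this point), and no aryne or fluoride is involved.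
- Against it: the equilibrating base and acid conditions deliver C1 in its trans configuration, so A9 is the 1-epimer of the target series. Correcting C1 against thermodynamics would need a separate kinetic protonation or a redox sequence. A7 with cis aryl groups as one enantiomer is itself a demanding target, and the remaining methyl ethers still need a Lewis acid.
- Comparison: structurally it keeps the stereotriad and sacrifices ring A, the opposite of the chosen plan. Mechanistically it is thermodynamic where the target needs kinetic control. In step count it is longer once A7 is included.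

Key step: step 5

Assumption: the (S,S)-configured ruthenium catalyst is taken to reduce the C1 epimer of 19 shown (Felkin-type matching, hydride anti to the C2 side of the indene); if the other epimer reacted faster, the (R,R)-catalyst would be used, which changes only the C8 carbinol configuration in 20 and 21, a centre that step 12 removes.

## Steps

Step 1
Reactants: 1 3,5-dimethoxyphenol
Product: 2 3,5-dimethoxyphenyl N-isopropylcarbamate
Conditions: i-PrNCO, Et3N (cat.), CH2Cl2, rt
Reagents that add atoms: isopropyl isocyanate CC(C)N=C=O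
Why: Carbamoylation of the phenol by addition to the isocyanate installs a strong director for ortho metalation that can later be removed by a mild amine-induced elimination.

Step 2
Reactants: 2 3,5-dimethoxyphenyl N-isopropylcarbamate
Product: 5 3,5-dimethoxy-2-(trimethylsilyl)phenyl N-isopropylcarbamate, via N-silyl carbamate 3 (not isolated), via N-silyl C-silyl carbamate 4 (not isolated)
Conditions: TBSOTf, TMEDA, Et2O, 0 °C to rt; n-BuLi, TMEDA, −78 °C; TMSCl, −78 °C to rt; aq. NaHSO4
Reagents that add atoms: chlorotrimethylsilane C[Si](C)(C)Cl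
Why: Snieckus directed ortho metalation: after transient N-silylation the carbamate and the neighbouring methoxy group cooperate, so lithiation occurs at the carbon between them and is trapped by the silyl chloride; the N-silyl group falls off on aqueous work-up.

Step 3
Reactants: 5 3,5-dimethoxy-2-(trimethylsilyl)phenyl N-isopropylcarbamate
Product: 7 3,5-dimethoxy-2-(trimethylsilyl)phenyl trifluoromethanesulfonate, via silylphenol 6 (not isolated)
Conditions: DBU, Et2NH, MeCN, 40 °C; then PhNTf2, rt
Reagents that add atoms: N-phenylbis(trifluoromethanesulfonimide) O=S(=O)(N(c1ccccc1)S(=O)(=O)C(F)(F)F)C(F)(F)F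
Why: Base-induced elimination of isopropyl isocyanate (trapped by diethylamine as the urea) frees the phenoxide, which is triflated in the same flask; this is the usual close of a Kobayashi aryne-precursor synthesis.

Step 4
Reactants: 8 4'-methoxyacetophenone; 9 methyl 3,5-dimethoxybenzoate
Product: 10 1-(3,5-dimethoxyphenyl)-3-(4-methoxyphenyl)propane-1,3-dione
Conditions: NaH, THF, reflux; aq. HCl
Reagents that add atoms: none
Why: Crossed Claisen condensation of the ketone enolate with a non-enolisable ester, driven by formation of the stabilised diketonate.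

Step 5
Reactants: 10 1-(3,5-dimethoxyphenyl)-3-(4-methoxyphenyl)propane-1,3-dione; 7 3,5-dimethoxy-2-(trimethylsilyl)phenyl trifluoromethanesulfonate
Product: 12 2-[2-(3,5-dimethoxybenzoyl)-3,5-dimethoxyphenyl]-1-(4-methoxyphenyl)ethanone, via 3,5-dimethoxybenzyne 11 (not isolated)
Conditions: KF, 18-crown-6, THF, 0 °C to rt (7 in slight excess)
Reagents that add atoms: none
Why: Fluoride attacks silicon of 7 and triflate leaves, giving aryne 11, while the acidic diketone 10 is present as its potassium enolate. The enolate carbon (C1) adds to the aryne carbon remote from the flanking methoxy group (the future C7a), so the aryl anion appears at C3a beside the C4 oxygen, where it is inductively stabilised; this is the normal polarity of a 3-alkoxyaryne and secures the first selectivity. The aryl anion adds to a neighbouring carbonyl (4-exo-trig) and the benzocyclobutenoxide fragments by retro-aldol cleavage of the old C1–C3 bond, so the arene ends up between C1 and C3; the four-membered ring is transient and no ring remains. The closest known reaction is the acyl-alkylation of arynes by β-ketoesters and 1,3-diketones (aryne σ-bond insertion). The second selectivity is which acyl group migrates: addition of the very basic aryl anion is irreversible, so the more electrophilic carbonyl is taken, and the 3,5-dimethoxybenzoyl carbon (two inductively withdrawing meta oxygens) is more electrophilic than the 4-methoxybenzoyl carbon (para oxygen in direct conjugation). No stereocentre is formed. Mild temperature and only a small excess of 7 limit a second arylation at the acidic C1 methylene of 12.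

Step 6
Reactants: 13 4-methoxybenzyl chloride
Product: 14 1-(4-methoxybenzyl)tetrahydrothiophenium tetrafluoroborate
Conditions: tetrahydrothiophene, NaBF4, acetone, rt
Reagents that add atoms: tetrahydrothiophene C1CCSC1; sodium tetrafluoroborate [Na+].F[B-](F)(F)F
Why: S-Alkylation of the sulfide by the activated benzylic chloride with anion metathesis; the non-nucleophilic counter-ion prevents reversal.

Step 7
Reactants: 12 2-[2-(3,5-dimethoxybenzoyl)-3,5-dimethoxyphenyl]-1-(4-methoxyphenyl)ethanone; 14 1-(4-methoxybenzyl)tetrahydrothiophenium tetrafluoroborate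
Product: 16 [3-(3,5-dimethoxyphenyl)-3-hydroxy-4,6-dimethoxy-2-(4-methoxyphenyl)-2,3-dihydro-1H-inden-1-yl](4-methoxyphenyl)methanone (racemic mixture of diastereomers), via epoxide 15 (not isolated)
Conditions: KOt-Bu (3 equiv), THF–DMSO, 0 °C to 50 °C
Reagents that add atoms: none
Why: Corey–Chaykovsky epoxidation followed by intramolecular enolate alkylation: the first equivalent of base turns the C8 ketone into its C1 enolate, which protects it, so the benzyl ylide adds to the C3 ketone and closes to epoxide 15. The C1 enolate then opens the epoxide (or intercepts the betaine) at the benzylic, 4-methoxyphenyl-activated C2 to close ring B; the stereocentres formed are removed or reset later.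

Step 8
Reactants: 16 [3-(3,5-dimethoxyphenyl)-3-hydroxy-4,6-dimethoxy-2-(4-methoxyphenyl)-2,3-dihydro-1H-inden-1-yl](4-methoxyphenyl)methanone
Product: 17 [3-(3,5-dimethoxyphenyl)-4,6-dimethoxy-2-(4-methoxyphenyl)-1H-inden-1-yl](4-methoxyphenyl)methanone (racemic, C1 labile)
Conditions: TsOH·H2O (cat.), toluene, 40 °C
Reagents that add atoms: none
Why: E1 dehydration: the C3 cation is stabilised by ring E and by the ortho and para oxygens of ring A and loses the C2 proton, so every diastereomer of 16 converges on the C2=C3 indene.

Step 9
Reactants: 17 [3-(3,5-dimethoxyphenyl)-4,6-dimethoxy-2-(4-methoxyphenyl)-1H-inden-1-yl](4-methoxyphenyl)methanone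
Product: 19 [4,6-bis(tert-butyldimethylsilyloxy)-3-[3,5-bis(tert-butyldimethylsilyloxy)phenyl]-2-[4-(tert-butyldimethylsilyloxy)phenyl]-1H-inden-1-yl][4-(tert-butyldimethylsilyloxy)phenyl]methanone (racemic, C1 labile), via hexaphenol 18 (not isolated)
Conditions: BBr3, CH2Cl2, −78 °C to rt; MeOH, evaporate; TBSCl, imidazole, DMF, rt
Reagents that add atoms: tert-butyldimethylsilyl chloride CC(C)(C)[Si](C)(C)Cl
Why: Lewis-acid cleavage of the six aryl methyl ethers and silylation of the crude hexaphenol; the exchange is done while no defined stereocentre exists, so that the final deprotection can be a neutral fluoride cleavage.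

Step 10
Reactants: 19 [4,6-bis(tert-butyldimethylsilyloxy)-3-[3,5-bis(tert-butyldimethylsilyloxy)phenyl]-2-[4-(tert-butyldimethylsilyloxy)phenyl]-1H-inden-1-yl][4-(tert-butyldimethylsilyloxy)phenyl]methanone
Product: 20 (S)-[(1S)-4,6-bis(tert-butyldimethylsilyloxy)-3-[3,5-bis(tert-butyldimethylsilyloxy)phenyl]-2-[4-(tert-butyldimethylsilyloxy)phenyl]-1H-inden-1-yl][4-(tert-butyldimethylsilyloxy)phenyl]methanol
Conditions: RuCl[(S,S)-TsDPEN](p-cymene) (cat.), HCO2H–Et3N (5:2), CH2Cl2, 30 °C
Reagents that add atoms: none
Why: Noyori–Ikariya asymmetric transfer hydrogenation with dynamic kinetic resolution: C1–H (α to carbonyl, benzylic and allylic) equilibrates the two enantiomers of 19 through the dienolate in the amine–formate medium, and the catalyst reduces the matched one, setting C8 by catalyst control and C1 by Felkin-type matching. The descriptor at C1 is S here and becomes R in 21 only because C2 loses CIP priority on saturation; the spatial arrangement is that of the target.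

Step 11
Reactants: 20 (S)-[(1S)-4,6-bis(tert-butyldimethylsilyloxy)-3-[3,5-bis(tert-butyldimethylsilyloxy)phenyl]-2-[4-(tert-butyldimethylsilyloxy)phenyl]-1H-inden-1-yl][4-(tert-butyldimethylsilyloxy)phenyl]methanol
Product: 21 (S)-[(1R,2R,3R)-4,6-bis(tert-butyldimethylsilyloxy)-3-[3,5-bis(tert-butyldimethylsilyloxy)phenyl]-2-[4-(tert-butyldimethylsilyloxy)phenyl]-2,3-dihydro-1H-inden-1-yl][4-(tert-butyldimethylsilyloxy)phenyl]methanol
Conditions: H2 (50 bar), 10% Pd/C, EtOAc, Et3N (trace), rt
Reagents that add atoms: none
Why: Heterogeneous catalytic hydrogenation adds both hydrogens syn to the alkene face opposite the bulky C1 carbinol side chain, so rings C and E end up cis to that side chain and the all-cis triad results; the trace of amine suppresses benzylic C–O hydrogenolysis.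

Step 12
Reactants: 21 (S)-[(1R,2R,3R)-4,6-bis(tert-butyldimethylsilyloxy)-3-[3,5-bis(tert-butyldimethylsilyloxy)phenyl]-2-[4-(tert-butyldimethylsilyloxy)phenyl]-2,3-dihydro-1H-inden-1-yl][4-(tert-butyldimethylsilyloxy)phenyl]methanol
Product: 22 [(1R,2R,3R)-4,6-bis(tert-butyldimethylsilyloxy)-3-[3,5-bis(tert-butyldimethylsilyloxy)phenyl]-2-[4-(tert-butyldimethylsilyloxy)phenyl]-2,3-dihydro-1H-inden-1-yl][4-(tert-butyldimethylsilyloxy)phenyl]methanone
Conditions: Dess–Martin periodinane, NaHCO3, CH2Cl2, 0 °C to rt
Reagents that add atoms: none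
Why: Dess–Martin oxidation of the secondary benzylic alcohol under buffered, near-neutral conditions returns the C8 ketone without enolising the now α-positioned C1; the phenols are protected against the oxidant.

Step 13
Reactants: 22 [(1R,2R,3R)-4,6-bis(tert-butyldimethylsilyloxy)-3-[3,5-bis(tert-butyldimethylsilyloxy)phenyl]-2-[4-(tert-butyldimethylsilyloxy)phenyl]-2,3-dihydro-1H-inden-1-yl][4-(tert-butyldimethylsilyloxy)phenyl]methanone
Product: 23 [(1R,2R,3R)-3-(3,5-dihydroxyphenyl)-4,6-dihydroxy-2-(4-hydroxyphenyl)-2,3-dihydro-1H-inden-1-yl](4-hydroxyphenyl)methanone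
Conditions: KHF2, MeOH, rt
Reagents that add atoms: none
Why: Bifluoride cleaves aryl silyl ethers selectively in a weakly acidic, non-basic medium, so the six phenols are freed without epimerising C1.

## Compound list

1 | 3,5-dimethoxyphenol | COc1cc(O)cc(OC)c1 | starting material
2 | 3,5-dimethoxyphenyl N-isopropylcarbamate | COc1cc(OC)cc(OC(=O)NC(C)C)c1 | intermediate
3 | 3,5-dimethoxyphenyl N-(tert-butyldimethylsilyl)-N-isopropylcarbamate (not isolated) | COc1cc(OC)cc(OC(=O)N(C(C)C)[Si](C)(C)C(C)(C)C)c1 | intermediate
4 | 3,5-dimethoxy-2-(trimethylsilyl)phenyl N-(tert-butyldimethylsilyl)-N-isopropylcarbamate (not isolated) | COc1cc(OC)c([Si](C)(C)C)c(OC(=O)N(C(C)C)[Si](C)(C)C(C)(C)C)c1 | intermediate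
5 | 3,5-dimethoxy-2-(trimethylsilyl)phenyl N-isopropylcarbamate | COc1cc(OC)c([Si](C)(C)C)c(OC(=O)NC(C)C)c1 | intermediate
6 | 3,5-dimethoxy-2-(trimethylsilyl)phenol (not isolated) | COc1cc(O)c([Si](C)(C)C)c(OC)c1 | intermediate
7 | 3,5-dimethoxy-2-(trimethylsilyl)phenyl trifluoromethanesulfonate | COc1cc(OC)c([Si](C)(C)C)c(OS(=O)(=O)C(F)(F)F)c1 | intermediate
8 | 4'-methoxyacetophenone | COc1ccc(cc1)C(C)=O | starting material
9 | methyl 3,5-dimethoxybenzoate | COC(=O)c1cc(OC)cc(OC)c1 | starting material
10 | 1-(3,5-dimethoxyphenyl)-3-(4-methoxyphenyl)propane-1,3-dione | COc1ccc(cc1)C(=O)CC(=O)c1cc(OC)cc(OC)c1 | intermediate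
11 | 3,5-dimethoxybenzyne (not isolated) | COC1=CC(OC)=CC#C1 | intermediate
12 | 2-[2-(3,5-dimethoxybenzoyl)-3,5-dimethoxyphenyl]-1-(4-methoxyphenyl)ethanone (achiral) | COc1ccc(cc1)C(=O)Cc1cc(OC)cc(OC)c1C(=O)c1cc(OC)cc(OC)c1 | intermediate
13 | 4-methoxybenzyl chloride | COc1ccc(CCl)cc1 | starting material
14 | 1-(4-methoxybenzyl)tetrahydrothiophenium tetrafluoroborate | COc1ccc(C[S+]2CCCC2)cc1.F[B-](F)(F)F | intermediate
15 | 2-{2-[2-(3,5-dimethoxyphenyl)-3-(4-methoxyphenyl)oxiran-2-yl]-3,5-dimethoxyphenyl}-1-(4-methoxyphenyl)ethanone (racemic, both epoxide diastereomers; not isolated) | COc1ccc(cc1)C(=O)Cc1cc(OC)cc(OC)c1C1(OC1c1ccc(OC)cc1)c1cc(OC)cc(OC)c1 | intermediate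
16 | [3-(3,5-dimethoxyphenyl)-3-hydroxy-4,6-dimethoxy-2-(4-methoxyphenyl)-2,3-dihydro-1H-inden-1-yl](4-methoxyphenyl)methanone (racemic, mixture of diastereomers) | COc1ccc(cc1)C(=O)C1C(c2ccc(OC)cc2)C(O)(c2cc(OC)cc(OC)c2)c2c(OC)cc(OC)cc21 | intermediate
17 | [3-(3,5-dimethoxyphenyl)-4,6-dimethoxy-2-(4-methoxyphenyl)-1H-inden-1-yl](4-methoxyphenyl)methanone (racemic, C1 labile) | COc1ccc(cc1)C(=O)C1C(c2ccc(OC)cc2)=C(c2cc(OC)cc(OC)c2)c2c(OC)cc(OC)cc21 | intermediate
18 | [3-(3,5-dihydroxyphenyl)-4,6-dihydroxy-2-(4-hydroxyphenyl)-1H-inden-1-yl](4-hydroxyphenyl)methanone (racemic; not isolated) | O=C(c1ccc(O)cc1)C1C(c2ccc(O)cc2)=C(c2cc(O)cc(O)c2)c2c(O)cc(O)cc21 | intermediate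
19 | hexakis-TBS ether of 18 (racemic, C1 labile) | O=C(c1ccc(O[Si](C)(C)C(C)(C)C)cc1)C1C(c2ccc(O[Si](C)(C)C(C)(C)C)cc2)=C(c2cc(O[Si](C)(C)C(C)(C)C)cc(O[Si](C)(C)C(C)(C)C)c2)c2c(O[Si](C)(C)C(C)(C)C)cc(O[Si](C)(C)C(C)(C)C)cc21 | intermediate
20 | (S)-carbinol of the (1S)-indene, hexakis-TBS ether | O[C@H](c1ccc(O[Si](C)(C)C(C)(C)C)cc1)[C@H]1c2cc(O[Si](C)(C)C(C)(C)C)cc(O[Si](C)(C)C(C)(C)C)c2C(c2cc(O[Si](C)(C)C(C)(C)C)cc(O[Si](C)(C)C(C)(C)C)c2)=C1c1ccc(O[Si](C)(C)C(C)(C)C)cc1 | intermediate
21 | (S)-carbinol of the all-cis (1R,2R,3R)-indane, hexakis-TBS ether | O[C@H](c1ccc(O[Si](C)(C)C(C)(C)C)cc1)[C@H]1c2cc(O[Si](C)(C)C(C)(C)C)cc(O[Si](C)(C)C(C)(C)C)c2[C@@H](c2cc(O[Si](C)(C)C(C)(C)C)cc(O[Si](C)(C)C(C)(C)C)c2)[C@H]1c1ccc(O[Si](C)(C)C(C)(C)C)cc1 | intermediate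
22 | hexakis-TBS ether of the target, all-cis (1R,2R,3R) | O=C(c1ccc(O[Si](C)(C)C(C)(C)C)cc1)[C@H]1c2cc(O[Si](C)(C)C(C)(C)C)cc(O[Si](C)(C)C(C)(C)C)c2[C@@H](c2cc(O[Si](C)(C)C(C)(C)C)cc(O[Si](C)(C)C(C)(C)C)c2)[C@H]1c1ccc(O[Si](C)(C)C(C)(C)C)cc1 | intermediate
23 | [(1R,2R,3R)-3-(3,5-dihydroxyphenyl)-4,6-dihydroxy-2-(4-hydroxyphenyl)-2,3-dihydro-1H-inden-1-yl](4-hydroxyphenyl)methanone | O=C(c1ccc(O)cc1)[C@H]1c2cc(O)cc(O)c2[C@@H](c2cc(O)cc(O)c2)[C@H]1c1ccc(O)cc1 | target

## Step count and risks

Total: 13 steps. Longest linear sequence: 11 steps (steps 1, 2, 3, 5, 7, 8, 9, 10, 11, 12, 13, from 1).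

Least certain steps:

**Step 5 (key step).** Most likely failure: migration of the wrong acyl group, that is, attack of the aryl anion on the 4-methoxybenzoyl carbonyl. The electronic bias between the two aryl ketones is real but not large for so reactive a nucleophile, and simple α-arylation without insertion is a second leak.
Fallback, from 9 and 7, returning at 12: 9 is condensed with the lithium enolate of methyl acetate (LiHMDS, THF, −78 °C) to give methyl 3-(3,5-dimethoxyphenyl)-3-oxopropanoate F1. F1 and 7 under fluoride give methyl 2-[2-(3,5-dimethoxybenzoyl)-3,5-dimethoxyphenyl]acetate F2; here only one ketone is present and the ester is not attacked, the established chemoselectivity of β-ketoester acyl-alkylation. Aminolysis with Me3Al and N,O-dimethylhydroxylamine hydrochloride gives 2-[2-(3,5-dimethoxybenzoyl)-3,5-dimethoxyphenyl]-N-methoxy-N-methylacetamide F3. 4-Methoxyphenylmagnesium bromide (4-MeOC6H4MgBr, THF, −20 °C) then gives 12, the doubly ortho-substituted diaryl ketone being the slower electrophile.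

**Step 7.** Most likely failure: sluggish ylide addition to the hindered, enolate-bearing diaryl ketone, or failure of the endo-type epoxide opening, whose trajectory is strained, so that the epoxide merely accumulates.
Fallback, from 12 and 14, returning at 17: the reaction is quenched cold and epoxide 15 is isolated. ZnI2 in CH2Cl2 induces Meinwald rearrangement with hydride shift to 2-(3,5-dimethoxyphenyl)-2-{2,4-dimethoxy-6-[2-(4-methoxyphenyl)-2-oxoethyl]phenyl}-1-(4-methoxyphenyl)ethanone F4. KOH in ethanol effects intramolecular aldol condensation of the C1 methylene onto the new C2 ketone to give the conjugated indene [1-(3,5-dimethoxyphenyl)-5,7-dimethoxy-2-(4-methoxyphenyl)-1H-inden-3-yl](4-methoxyphenyl)methanone F5. Deprotonation with lithium diisopropylamide at −78 °C and kinetic α-protonation with acetic acid moves the double bond out of conjugation and gives 17.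

**Step 10.** Most likely failure: drift of the double bond into conjugation with the C8 carbonyl through the same dienolate that racemises C1, which removes the stereocentre from the reducible ketone, or weak discrimination between the two C1 epimers.
Fallback, from 19, returning at 20: non-basic, catalyst-controlled Corey–Bakshi–Shibata reduction (2-methyl-CBS-oxazaborolidine, catecholborane, toluene, −40 °C; the enantiomer that delivers the (S)-carbinol is used) without any racemisation. It gives 20 together with its C1 epimer, (S)-[(1R)-4,6-bis(tert-butyldimethylsilyloxy)-3-[3,5-bis(tert-butyldimethylsilyloxy)phenyl]-2-[4-(tert-butyldimethylsilyloxy)phenyl]-1H-inden-1-yl][4-(tert-butyldimethylsilyloxy)phenyl]methanol F6. The two are separated by chromatography; F6 is returned to racemic 19 by Dess–Martin oxidation and recycled.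

**Step 11.** Most likely failure: slow reduction of the crowded tetrasubstituted alkene, migration of the double bond toward C1 on the metal before reduction (scrambling C1), or hydrogenolysis of the benzylic C8–O bond; the six silyl ethers add bulk.
Fallback, from 17, returning at 23: the methyl ethers are kept. Transfer hydrogenation of 17 as in step 10 gives (S)-[(1S)-3-(3,5-dimethoxyphenyl)-4,6-dimethoxy-2-(4-methoxyphenyl)-1H-inden-1-yl](4-methoxyphenyl)methanol F7. Hydrogenation of this less encumbered alkene gives (S)-[(1R,2R,3R)-3-(3,5-dimethoxyphenyl)-4,6-dimethoxy-2-(4-methoxyphenyl)-2,3-dihydro-1H-inden-1-yl](4-methoxyphenyl)methanol F8. Dess–Martin oxidation gives [(1R,2R,3R)-3-(3,5-dimethoxyphenyl)-4,6-dimethoxy-2-(4-methoxyphenyl)-2,3-dihydro-1H-inden-1-yl](4-methoxyphenyl)methanone F9, and BBr3 (CH2Cl2, −78 to 0 °C) gives 23. The price is a Lewis-acid deprotection with C1 already in place.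

## Further compounds

F1 | step 5 | methyl 3-(3,5-dimethoxyphenyl)-3-oxopropanoate | COC(=O)CC(=O)c1cc(OC)cc(OC)c1
F2 | step 5 | methyl 2-[2-(3,5-dimethoxybenzoyl)-3,5-dimethoxyphenyl]acetate | COC(=O)Cc1cc(OC)cc(OC)c1C(=O)c1cc(OC)cc(OC)c1
F3 | step 5 | 2-[2-(3,5-dimethoxybenzoyl)-3,5-dimethoxyphenyl]-N-methoxy-N-methylacetamide | CON(C)C(=O)Cc1cc(OC)cc(OC)c1C(=O)c1cc(OC)cc(OC)c1
F4 | step 7 | 2-(3,5-dimethoxyphenyl)-2-{2,4-dimethoxy-6-[2-(4-methoxyphenyl)-2-oxoethyl]phenyl}-1-(4-methoxyphenyl)ethanone (racemic) | COc1ccc(cc1)C(=O)Cc1cc(OC)cc(OC)c1C(C(=O)c1ccc(OC)cc1)c1cc(OC)cc(OC)c1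
F5 | step 7 | [1-(3,5-dimethoxyphenyl)-5,7-dimethoxy-2-(4-methoxyphenyl)-1H-inden-3-yl](4-methoxyphenyl)methanone (racemic) | COc1ccc(cc1)C(=O)C1=C(c2ccc(OC)cc2)C(c2cc(OC)cc(OC)c2)c2c(OC)cc(OC)cc21
F6 | step 10 | (S)-carbinol of the (1R)-indene, hexakis-TBS ether (C1 epimer of 20) | O[C@H](c1ccc(O[Si](C)(C)C(C)(C)C)cc1)[C@@H]1c2cc(O[Si](C)(C)C(C)(C)C)cc(O[Si](C)(C)C(C)(C)C)c2C(c2cc(O[Si](C)(C)C(C)(C)C)cc(O[Si](C)(C)C(C)(C)C)c2)=C1c1ccc(O[Si](C)(C)C(C)(C)C)cc1
F7 | step 11 | (S)-[(1S)-3-(3,5-dimethoxyphenyl)-4,6-dimethoxy-2-(4-methoxyphenyl)-1H-inden-1-yl](4-methoxyphenyl)methanol | O[C@H](c1ccc(OC)cc1)[C@H]1c2cc(OC)cc(OC)c2C(c2cc(OC)cc(OC)c2)=C1c1ccc(OC)cc1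
F8 | step 11 | (S)-[(1R,2R,3R)-3-(3,5-dimethoxyphenyl)-4,6-dimethoxy-2-(4-methoxyphenyl)-2,3-dihydro-1H-inden-1-yl](4-methoxyphenyl)methanol | O[C@H](c1ccc(OC)cc1)[C@H]1c2cc(OC)cc(OC)c2[C@@H](c2cc(OC)cc(OC)c2)[C@H]1c1ccc(OC)cc1
F9 | step 11 | [(1R,2R,3R)-3-(3,5-dimethoxyphenyl)-4,6-dimethoxy-2-(4-methoxyphenyl)-2,3-dihydro-1H-inden-1-yl](4-methoxyphenyl)methanone | O=C(c1ccc(OC)cc1)[C@H]1c2cc(OC)cc(OC)c2[C@@H](c2cc(OC)cc(OC)c2)[C@H]1c1ccc(OC)cc1
A1 | alternative 1 | 1-(4-acetoxyphenyl)-2-diazo-2-{3,5-diacetoxy-2-[(1R)-2-(4-acetoxyphenyl)-1-(3,5-diacetoxyphenyl)ethyl]phenyl}ethanone | CC(=O)Oc1ccc(cc1)C(=O)C(=[N+]=[N-])c1cc(OC(C)=O)cc(OC(C)=O)c1[C@H](Cc1ccc(OC(C)=O)cc1)c1cc(OC(C)=O)cc(OC(C)=O)c1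
A2 | alternative 1 | hexaacetate of the target, all-cis (1R,2R,3R) | O=C(c1ccc(OC(C)=O)cc1)[C@H]1c2cc(OC(C)=O)cc(OC(C)=O)c2[C@@H](c2cc(OC(C)=O)cc(OC(C)=O)c2)[C@H]1c1ccc(OC(C)=O)cc1
A3 | alternative 2 | [4-(benzyloxy)phenyl][4,6-bis(benzyloxy)-1H-inden-1-yl]methanol, C1 configured as in the target | OC(c1ccc(OCc2ccccc2)cc1)[C@@H]1C=Cc2c(OCc3ccccc3)cc(OCc3ccccc3)cc12
A4 | alternative 2 | 1-iodo-3,5-bis(benzyloxy)benzene | Ic1cc(OCc2ccccc2)cc(OCc2ccccc2)c1
A5 | alternative 2 | 4-(benzyloxy)phenylboronic acid | OB(O)c1ccc(OCc2ccccc2)cc1
A6 | alternative 2 | all-cis 1-{[4-(benzyloxy)phenyl](hydroxy)methyl}-2-[4-(benzyloxy)phenyl]-3-[3,5-bis(benzyloxy)phenyl]-4,6-bis(benzyloxy)indane | OC(c1ccc(OCc2ccccc2)cc1)[C@H]1c2cc(OCc3ccccc3)cc(OCc3ccccc3)c2[C@@H](c2cc(OCc3ccccc3)cc(OCc3ccccc3)c2)[C@H]1c1ccc(OCc2ccccc2)cc1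
A7 | alternative 3 | 4-(3,5-dimethoxyphenyl)-2-(4-methoxybenzoyl)-3-(4-methoxyphenyl)cyclopentanone, aryl groups cis, C2 epimerisable | O=C(c1ccc(OC)cc1)C1C(=O)C[C@@H](c2cc(OC)cc(OC)c2)[C@H]1c1ccc(OC)cc1
A8 | alternative 3 | methyl 2-(2-methyl-1,3-dioxolan-2-yl)acetate | COC(=O)CC1(C)OCCO1
A9 | alternative 3 | tetramethyl ether of the 1-epimer of the target, (1S,2R,3R), ring A as the free 4,6-diol | O=C(c1ccc(OC)cc1)[C@@H]1c2cc(O)cc(O)c2[C@@H](c2cc(OC)cc(OC)c2)[C@H]1c1ccc(OC)cc1
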